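The cycloheptene (ring B) is closed at its most hindered bond, C1–C10 (daucane numbering, defined below), by a samarium-mediated intramolecular Reformatsky aldol reaction: a tertiary α-bromo ketone in the cyclopentane (ring A, temporary C2 carbonyl) is reduced to a tetrasubstituted samarium enolate that adds to a tethered (Z)-enal, uniting two formerly electrophilic carbons. The step exploits the vicinal relationship of the quaternary ring-fusion carbon C1 and the oxygenated C10, an aldol pattern once C2 is a ketone, and sets ring B, C1 and C10 at once. The precursor is a monocyclic bromo ketone carved from (−)-α-thujone by opening its cyclopropane; the C2 oxygen is erased afterwards.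

Key step: step 13

Numbering used for all intermediates (daucane): C1 = methyl-bearing ring-fusion carbon; C2, C3 = ring A methylenes; C4 = C(OH)(isopropyl); C5 = ring-fusion CH; C6 = CH–O–aroyl; C7 = CH2; C8 = C(CH3)=; C9 = =CH; C10 = CH–O–isovaleryl.

Assumption: C1 of the monocyclic ketones 2–14 is drawn with the configuration inherited from 1 although it is epimerisable, and the acetal carbon of 8 and 9 and the bromine-bearing carbon of 16–18 are left unassigned (mixtures); all are erased or reset by step 13.

Step 1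
Reactants: 1 (−)-α-thujone
Product: 3 (2R,3S,4S)-4-hydroxy-3-(hydroxymethyl)-2-methyl-4-(propan-2-yl)cyclopentan-1-one, via organomercury trifluoroacetate 2 (not isolated)
Conditions: Hg(OCOCF3)2, THF–H2O, 0 → 23 °C; then O2, NaBH4, DMF, 0 °C
Reagents that add atoms: water (O); dioxygen (O=O); mercury bis(trifluoroacetate) (O=C(O[Hg]OC(=O)C(F)(F)F)C(F)(F)F, retained only in 2)
Why: Corner mercuration of the cyclopropane at its CH2 carbon should cleave the bond to the isopropyl-bearing carbon, water adding there with inversion so that the new C4 hydroxyl is trans and the isopropyl cis to the C5 CH2 arm (C5 is retained from 1), and dioxygen trapping of the primary radical during borohydride demercuration gives the C6 alcohol (cyclopropane hydroxymercuration followed by oxidative demercuration).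

Step 2
Reactants: 3 diol ketone
Product: 4 (1R,2R,5S)-5-hydroxy-2-methyl-3-oxo-5-(propan-2-yl)cyclopentane-1-carbaldehyde
Conditions: Dess–Martin periodinane, CH2Cl2, 0 → 23 °C
Reagents that add atoms: none
Why: Dess–Martin oxidation takes the primary alcohol to the C6 aldehyde, returns any ring alcohol formed by over-reduction in step 1 to the ketone, cannot touch the tertiary alcohol and is non-basic, which protects the α-stereocentre C5.

Step 3
Reactants: 4 hydroxy keto aldehyde
Product: 5 (1R,2R,5S)-2-methyl-3-oxo-5-(propan-2-yl)-5-[(triethylsilyl)oxy]cyclopentane-1-carbaldehyde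
Conditions: Et3SiOTf, 2,6-lutidine, CH2Cl2, −78 °C
Reagents that add atoms: triethylsilyl trifluoromethanesulfonate (CC[Si](CC)(CC)OS(=O)(=O)C(F)(F)F)
Why: Silylation of the tertiary alcohol with the reactive silyl triflate at low temperature is faster than enol silylation and blocks retro-aldol cleavage and proton transfer in later steps (silyl ether protection).

Step 4
Reactants: 6 1,1-diethoxy-3-methylbut-2-ene
Product: 7 (1E)-1-ethoxy-3-methylbuta-1,3-diene
Conditions: KHSO4 (cat.), 140 °C, distillation
Reagents that add atoms: none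
Why: Acid-catalysed 1,4-elimination of ethanol from the α,β-unsaturated acetal gives the 1-alkoxy diene, the (E)-isomer being the favoured and the reactive one (acetal pyrolysis).

Step 5
Reactants: 5 aldehyde; 7 diene
Product: 8 (2R,3S,4S)-3-[(2R)-6-ethoxy-4-methyl-3,6-dihydro-2H-pyran-2-yl]-2-methyl-4-(propan-2-yl)-4-[(triethylsilyl)oxy]cyclopentan-1-one
Conditions: [CrCl(L)] (5 mol %, trivalent chromium, L = dianion of the Schiff base of cis-1-aminoindan-2-ol and 3-(1-adamantyl)-2-hydroxy-5-methylbenzaldehyde, antipode matched to Felkin attack), 4 Å MS, t-BuOMe, 23 °C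
Reagents that add atoms: none
Why: A concerted Lewis-acid-catalysed hetero-Diels–Alder reaction through the s-cis diene locks C8=C9 as the (Z)-alkene inside the dihydropyran, and the aldehyde is attacked on its Felkin–Anh face (quaternary C4 anti to the incoming diene terminus), which sets the (6R) carbinol centre, the catalyst antipode being chosen to reinforce this preference.

Step 6
Reactants: 8 cyclic acetal
Product: 10 (2R,3S,4S)-3-[(1R,3Z)-1,5-dihydroxy-3-methylpent-3-en-1-yl]-2-methyl-4-(propan-2-yl)-4-[(triethylsilyl)oxy]cyclopentan-1-one, via lactol 9 (not isolated)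
Conditions: PPTS (cat.), acetone–H2O, 23 °C; then NaBH(OAc)3, AcOH, THF, 35 °C
Reagents that add atoms: water (O)
Why: Mild aqueous acid hydrolyses the allylic acetal to the lactol, whose open hydroxy-enal form is reduced by the aldehyde-selective triacetoxyborohydride while the hindered ring ketone is left, no stereocentre being touched and the (Z)-alkene retained (acetal hydrolysis, chemoselective hydride reduction).

Step 7
Reactants: 10 diol
Product: 11 the C10 (primary) triethylsilyl ether of 10
Conditions: Et3SiCl, imidazole, CH2Cl2, −78 °C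
Reagents that add atoms: chlorotriethylsilane (CC[Si](Cl)(CC)CC)
Why: The unhindered primary allylic hydroxyl is silylated much faster than the hindered secondary C6 hydroxyl at low temperature (selective silyl ether formation).

Step 8
Reactants: 12 4-[(tert-butyldimethylsilyl)oxy]benzaldehyde
Product: 13 4-[(tert-butyldimethylsilyl)oxy]benzoic acid
Conditions: NaClO2, NaH2PO4, 2-methylbut-2-ene, t-BuOH–H2O, 23 °C
Reagents that add atoms: sodium chlorite ([Na+].[O-]Cl=O)
Why: Pinnick oxidation converts the aromatic aldehyde to the acid under buffered conditions that leave the aryl silyl ether intact.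

Step 9
Reactants: 11 secondary alcohol; 13 acid
Product: 14 the C6 4-[(tert-butyldimethylsilyl)oxy]benzoate of 11
Conditions: EDC·HCl, DMAP, CH2Cl2, 23 °C
Reagents that add atoms: none
Why: Carbodiimide/DMAP (Steglich) esterification acylates the only free hydroxyl, at C6, with retention because the C–O bond is not broken.

Step 10
Reactants: 14 ketone
Product: 16 tertiary α-bromo ketone (14 brominated at C1), via trimethylsilyl enol ether 15 (not isolated)
Conditions: Me3SiOTf, Et3N, CH2Cl2, 0 → 23 °C; then NBS, THF, −78 °C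
Reagents that add atoms: N-bromosuccinimide (O=C1CCC(=O)N1Br); trimethylsilyl trifluoromethanesulfonate (C[Si](C)(C)OS(=O)(=O)C(F)(F)F, retained only in 15)
Why: Thermodynamic silyl enol ether formation should occur toward the more substituted C1 (C3 is shielded by the fully substituted C4) and NBS brominates the enol ether at C1 far faster than it attacks the trisubstituted alkene, giving the tertiary α-bromo ketone regiospecifically (α-bromination via a silyl enol ether).

Step 11
Reactants: 16 bromo ketone
Product: 17 the primary (Z)-allylic alcohol from 16 (C10–OH)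
Conditions: PPTS (cat.), MeOH–CH2Cl2, 0 °C
Reagents that add atoms: none
Why: Mild acidic methanolysis cleaves the primary triethylsilyl ether much faster than the hindered tertiary one and the aryl silyl ether (selective desilylation).

Step 12
Reactants: 17 allylic alcohol
Product: 18 the (Z)-enal from 17 (C10 aldehyde)
Conditions: MnO2, CH2Cl2, 23 °C
Reagents that add atoms: none
Why: Manganese dioxide oxidises the allylic alcohol to the enal under neutral conditions that keep the (Z)-geometry, the tertiary bromide and the esters intact (allylic oxidation).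

Step 13
Reactants: 18 bromo keto enal
Product: 20 (1R,4S,5S,6R,10R)-6-{4-[(tert-butyldimethylsilyl)oxy]benzoyloxy}-10-hydroxy-4-[(triethylsilyl)oxy]dauc-8-en-2-one (cis-fused), via samarium enolate 19 (not isolated)
Conditions: SmI2 (2.5 equiv), THF, −78 °C, slow addition of 18 at high dilution; then aq. NH4Cl
Reagents that add atoms: samarium diiodide (I[Sm]I, retained only in 19)
Why: Two single-electron transfers from SmI2 cleave the tertiary C1–Br bond and give the fully substituted samarium enolate regiospecifically, which adds 1,2 to the tethered (Z)-enal (intramolecular samarium Reformatsky-type aldol; closest known reaction type: SmI2-mediated α-bromo ketone–aldehyde cyclisations to seven- and eight-membered carbocycles). Ring B is closed in a 7-(enolexo)-exo-trig mode through a six-membered Zimmerman–Traxler chair in which trivalent samarium bridges the enolate and aldehyde oxygens. The quaternary centre C1 is controlled by the C5 stereocentre: the five-atom tether can reach only the enolate face syn to the C5–C6 bond, which gives the cis ring fusion with the C1 methyl on the opposite face. C10 is controlled by the chair: the vinyl arm C9 sits pseudo-equatorial, anti to the C1–C2 bond, so the carbinol oxygen ends gauche to the C1 methyl (cis to it on ring B) and anti to C5, as the target requires. The step needs C–Br reduction before enal reduction, 1,2- over 1,4-addition and aldol addition over acyl transfer from the C6 ester; these should be secured by the much faster reduction of α-bromo ketones at −78 °C, the oxophilic chelated transition state and the low electrophilicity of the electron-rich aryl ester. The (Z)-enal geometry, which alone allows closure, is fixed in step 5 and preserved by the neutral oxidation in step 12.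

Step 14
Reactants: 20 β-hydroxy ketone
Product: 21 the 10-O-(3-methylbutanoyl) ester of 20
Conditions: isovaleric anhydride, DMAP, Et3N, CH2Cl2, 23 → 40 °C
Reagents that add atoms: 3-methylbutanoic anhydride (CC(C)CC(=O)OC(=O)CC(C)C)
Why: DMAP-catalysed acylation esterifies the only free hydroxyl (C10) with retention and at the same time blocks retro-aldol cleavage in the following steps.

Step 15
Reactants: 21 keto diester
Product: 22 the C2 tosylhydrazone of 21
Conditions: TsNHNH2, AcOH (cat.), EtOH, 60 °C
Reagents that add atoms: 4-methylbenzenesulfonohydrazide (Cc1ccc(S(=O)(=O)NN)cc1)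
Why: Condensation of the cyclopentanone with tosylhydrazide gives the tosylhydrazone, the first stage of a Caglioti-type deoxygenation, without involving any stereocentre.

Step 16
Reactants: 22 tosylhydrazone
Product: 23 (1R,4S,5S,6R,10R)-6-{4-[(tert-butyldimethylsilyl)oxy]benzoyloxy}-10-(3-methylbutanoyloxy)-4-[(triethylsilyl)oxy]dauc-8-ene
Conditions: catecholborane, CHCl3, 0 °C; then NaOAc·3H2O, reflux
Reagents that add atoms: none
Why: Hydride delivery from catecholborane to the C=N bond followed by acetate-induced loss of sulfinate and dinitrogen replaces C=N by CH2 (Kabalka variant of the Caglioti reduction), a method that tolerates esters, silyl ethers and the isolated trisubstituted alkene.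

Step 17
Reactants: 23 bis-silyl ether
Product: 24 target, (1R,4S,5S,6R,10R)-4-hydroxy-6-(4-hydroxybenzoyloxy)-10-(3-methylbutanoyloxy)dauc-8-ene
Conditions: HF·pyridine, pyridine, THF, 0 → 23 °C
Reagents that add atoms: none
Why: Buffered fluoride cleaves both the tertiary triethylsilyl ether and the aryl silyl ether under non-basic conditions that avoid acyl migration (global desilylation).

Compound list
1 | (−)-α-thujone, (1S,4R,5R)-4-methyl-1-(propan-2-yl)bicyclo[3.1.0]hexan-3-one | C[C@H]1C(=O)C[C@@]2(C(C)C)[C@@H]1C2 | starting material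
2 | organomercury trifluoroacetate, 3 with CH2–Hg–OCOCF3 in place of CH2OH | C[C@H]1C(=O)C[C@](O)(C(C)C)[C@@H]1C[Hg]OC(=O)C(F)(F)F | intermediate
3 | (2R,3S,4S)-4-hydroxy-3-(hydroxymethyl)-2-methyl-4-(propan-2-yl)cyclopentan-1-one | C[C@H]1C(=O)C[C@](O)(C(C)C)[C@@H]1CO | intermediate
4 | (1R,2R,5S)-5-hydroxy-2-methyl-3-oxo-5-(propan-2-yl)cyclopentane-1-carbaldehyde | C[C@H]1C(=O)C[C@](O)(C(C)C)[C@@H]1C=O | intermediate
5 | (1R,2R,5S)-2-methyl-3-oxo-5-(propan-2-yl)-5-[(triethylsilyl)oxy]cyclopentane-1-carbaldehyde | C[C@H]1C(=O)C[C@](O[Si](CC)(CC)CC)(C(C)C)[C@@H]1C=O | intermediate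
6 | 1,1-diethoxy-3-methylbut-2-ene | CCOC(OCC)C=C(C)C | starting material
7 | (1E)-1-ethoxy-3-methylbuta-1,3-diene | CCO/C=C/C(C)=C | intermediate
8 | (2R,3S,4S)-3-[(2R)-6-ethoxy-4-methyl-3,6-dihydro-2H-pyran-2-yl]-2-methyl-4-(propan-2-yl)-4-[(triethylsilyl)oxy]cyclopentan-1-one | C[C@H]1C(=O)C[C@](O[Si](CC)(CC)CC)(C(C)C)[C@@H]1[C@H]2CC(C)=CC(OCC)O2 | intermediate
9 | lactol, 8 with OH in place of OEt | C[C@H]1C(=O)C[C@](O[Si](CC)(CC)CC)(C(C)C)[C@@H]1[C@H]2CC(C)=CC(O)O2 | intermediate
10 | (2R,3S,4S)-3-[(1R,3Z)-1,5-dihydroxy-3-methylpent-3-en-1-yl]-2-methyl-4-(propan-2-yl)-4-[(triethylsilyl)oxy]cyclopentan-1-one | C[C@H]1C(=O)C[C@](O[Si](CC)(CC)CC)(C(C)C)[C@@H]1[C@H](O)C/C(C)=C\CO | intermediate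
11 | 10 with the primary C10 hydroxyl as triethylsilyl ether | C[C@H]1C(=O)C[C@](O[Si](CC)(CC)CC)(C(C)C)[C@@H]1[C@H](O)C/C(C)=C\CO[Si](CC)(CC)CC | intermediate
12 | 4-[(tert-butyldimethylsilyl)oxy]benzaldehyde | O=Cc1ccc(O[Si](C)(C)C(C)(C)C)cc1 | starting material
13 | 4-[(tert-butyldimethylsilyl)oxy]benzoic acid | OC(=O)c1ccc(O[Si](C)(C)C(C)(C)C)cc1 | intermediate
14 | C6 4-[(tert-butyldimethylsilyl)oxy]benzoate of 11 | C[C@H]1C(=O)C[C@](O[Si](CC)(CC)CC)(C(C)C)[C@@H]1[C@H](OC(=O)c2ccc(O[Si](C)(C)C(C)(C)C)cc2)C/C(C)=C\CO[Si](CC)(CC)CC | intermediate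
15 | trimethylsilyl enol ether of 14 (C1=C2, OSiMe3 on C2) | CC1=C(O[Si](C)(C)C)C[C@](O[Si](CC)(CC)CC)(C(C)C)[C@@H]1[C@H](OC(=O)c2ccc(O[Si](C)(C)C(C)(C)C)cc2)C/C(C)=C\CO[Si](CC)(CC)CC | intermediate
16 | tertiary α-bromo ketone, 14 with Br on C1 | CC1(Br)C(=O)C[C@](O[Si](CC)(CC)CC)(C(C)C)[C@@H]1[C@H](OC(=O)c2ccc(O[Si](C)(C)C(C)(C)C)cc2)C/C(C)=C\CO[Si](CC)(CC)CC | intermediate
17 | primary (Z)-allylic alcohol from 16 | CC1(Br)C(=O)C[C@](O[Si](CC)(CC)CC)(C(C)C)[C@@H]1[C@H](OC(=O)c2ccc(O[Si](C)(C)C(C)(C)C)cc2)C/C(C)=C\CO | intermediate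
18 | (Z)-enal from 17 | CC1(Br)C(=O)C[C@](O[Si](CC)(CC)CC)(C(C)C)[C@@H]1[C@H](OC(=O)c2ccc(O[Si](C)(C)C(C)(C)C)cc2)C/C(C)=C\C=O | intermediate
19 | samarium enolate (C1=C2–O–SmI2) formed from 18 | CC1=C(O[Sm](I)I)C[C@](O[Si](CC)(CC)CC)(C(C)C)[C@@H]1[C@H](OC(=O)c2ccc(O[Si](C)(C)C(C)(C)C)cc2)C/C(C)=C\C=O | intermediate
20 | (1R,4S,5S,6R,10R)-6-{4-[(tert-butyldimethylsilyl)oxy]benzoyloxy}-10-hydroxy-4-[(triethylsilyl)oxy]dauc-8-en-2-one | CC1=C[C@@H](O)[C@]2(C)C(=O)C[C@](O[Si](CC)(CC)CC)(C(C)C)[C@@H]2[C@H](OC(=O)c2ccc(O[Si](C)(C)C(C)(C)C)cc2)C1 | intermediate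
21 | 10-O-(3-methylbutanoyl) ester of 20 | CC1=C[C@@H](OC(=O)CC(C)C)[C@]2(C)C(=O)C[C@](O[Si](CC)(CC)CC)(C(C)C)[C@@H]2[C@H](OC(=O)c2ccc(O[Si](C)(C)C(C)(C)C)cc2)C1 | intermediate
22 | C2 tosylhydrazone of 21 (stereocentres unchanged) | CC1=C[C@@H](OC(=O)CC(C)C)[C@]2(C)C(=NNS(=O)(=O)c3ccc(C)cc3)C[C@](O[Si](CC)(CC)CC)(C(C)C)[C@@H]2[C@H](OC(=O)c2ccc(O[Si](C)(C)C(C)(C)C)cc2)C1 | intermediate
23 | (1R,4S,5S,6R,10R)-6-{4-[(tert-butyldimethylsilyl)oxy]benzoyloxy}-10-(3-methylbutanoyloxy)-4-[(triethylsilyl)oxy]dauc-8-ene | CC1=C[C@@H](OC(=O)CC(C)C)[C@]2(C)CC[C@](O[Si](CC)(CC)CC)(C(C)C)[C@@H]2[C@H](OC(=O)c2ccc(O[Si](C)(C)C(C)(C)C)cc2)C1 | intermediate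
24 | (1R,4S,5S,6R,10R)-4-hydroxy-6-(4-hydroxybenzoyloxy)-10-(3-methylbutanoyloxy)dauc-8-ene, cis-fused (CNP0086724.1) | CC1=C[C@@H](OC(=O)CC(C)C)[C@]2(C)CC[C@](O)(C(C)C)[C@@H]2[C@H](OC(=O)c2ccc(O)cc2)C1 | target

Total step count: 17. Longest linear sequence: 15 steps from 1 (steps 1–3, 5–7 and 9–17); steps 4 and 8 make the two side fragments.

Steps most likely to fail

1. Step 13 (key step). Protonation of the samarium enolate (plain debromination), reduction of the enal (pinacol-type coupling) or deprotonation of the enal at C7 with loss of the C6 ester may outrun the seven-membered ring closure. The fallback is a Lewis-acid-driven Mukaiyama aldol closure that sets out from 14 and comes back at 20. Ketone 14 is converted with t-BuMe2SiOTf/Et3N into the thermodynamic tert-butyldimethylsilyl enol ether F1. PPTS in MeOH frees the primary allylic alcohol F2 and MnO2 gives the (Z)-enal F3. BF3·OEt2 in CH2Cl2 at −78 °C then closes ring B by intramolecular Mukaiyama aldol addition and gives 20 after aqueous work-up.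

2. Step 5. The cycloaddition may be slow at the hindered α-branched aldehyde, so that a stepwise Mukaiyama-type addition (loss of the (Z)-geometry) or poor facial selectivity competes. The fallback sets out from 5 and comes back at 8. A Felkin-controlled Hosomi–Sakurai addition of methallyltrimethylsilane (BF3·OEt2, −78 °C) gives the homoallylic alcohol F4. Transacetalisation with acrolein diethyl acetal (PPTS, toluene, 60 °C) gives the mixed acetal F5. Ring-closing metathesis with the second-generation Grubbs catalyst RuCl2(H2IMes)(PCy3)(=CHPh) forms the (Z)-configured dihydropyran 8.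

3. Step 1. During demercuration, hydrogen capture by the primary C6 radical (reduction to a methyl group) and over-reduction of the ring ketone compete with oxygen capture. The fallback sets out from organomercurial 2 and comes back at 4, so that step 2 is not needed. Iodinolysis (I2, KI) gives the iodo ketol F6, and Ganem oxidation of the primary iodide (anhydrous Me3NO, DMSO, 23 °C) gives aldehyde 4 directly.

Further compounds
F1 | step 13 | tert-butyldimethylsilyl enol ether of 14 (C1=C2, silyloxy on C2) | CC1=C(O[Si](C)(C)C(C)(C)C)C[C@](O[Si](CC)(CC)CC)(C(C)C)[C@@H]1[C@H](OC(=O)c2ccc(O[Si](C)(C)C(C)(C)C)cc2)C/C(C)=C\CO[Si](CC)(CC)CC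
F2 | step 13 | primary (Z)-allylic alcohol from F1 | CC1=C(O[Si](C)(C)C(C)(C)C)C[C@](O[Si](CC)(CC)CC)(C(C)C)[C@@H]1[C@H](OC(=O)c2ccc(O[Si](C)(C)C(C)(C)C)cc2)C/C(C)=C\CO
F3 | step 13 | (Z)-enal from F2 | CC1=C(O[Si](C)(C)C(C)(C)C)C[C@](O[Si](CC)(CC)CC)(C(C)C)[C@@H]1[C@H](OC(=O)c2ccc(O[Si](C)(C)C(C)(C)C)cc2)C/C(C)=C\C=O
F4 | step 5 | (2R,3S,4S)-3-[(1R)-1-hydroxy-3-methylbut-3-en-1-yl]-2-methyl-4-(propan-2-yl)-4-[(triethylsilyl)oxy]cyclopentan-1-one | C[C@H]1C(=O)C[C@](O[Si](CC)(CC)CC)(C(C)C)[C@@H]1[C@H](O)CC(C)=C
F5 | step 5 | mixed acetal of F4 (C6–O–CH(OEt)–CH=CH2) | C[C@H]1C(=O)C[C@](O[Si](CC)(CC)CC)(C(C)C)[C@@H]1[C@H](OC(OCC)C=C)CC(C)=C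
F6 | step 1 | (2R,3R,4S)-4-hydroxy-3-(iodomethyl)-2-methyl-4-(propan-2-yl)cyclopentan-1-one | C[C@H]1C(=O)C[C@](O)(C(C)C)[C@@H]1CI
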